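## The problem

Compound 18 is a (3R)-isoflavan: a 7-hydroxychroman (rings A and C) whose C3 carries a ring B that is at once a 2'-phenol, a 3'-prenylarene and, through O4' and C5', the benzo ring of a 2,2-dimethyl-2H-chromene. The two aryl halves are joined only through C3 and its two methylene neighbours, so ring C can be closed at O1–C2, at O1–C8a or through C3–C4, and the choice decides how convergent the synthesis is. C3 is the only stereocentre. Nothing else in the molecule can direct it, so its configuration must come from a catalyst or an auxiliary, and it must be protected from enolisation whenever C2 stands at the carbonyl oxidation level. Ring B poses a regiochemical problem of its own: the prenyl group has to enter between the two oxygens of a resorcinol, and the pyran then has to be fused in the linear sense at O4'/C5'. A prenyl group ortho to a free phenol cyclises to a dimethylchroman under protic or Lewis acid, and the two alkenes exclude hydrogenation, hydrogenolysis and electrophilic oxidants, so protecting groups have to leave under neutral conditions. The 2'-OH must also stay masked whenever C2 is activated, because it could close a five-membered benzofuran ring onto C2 in competition with O1. The enabling feature is that C4 is a benzylic CH2 ortho to O1 on ring A: C4, C4a, C8a and O1 form a latent o-quinone methide, while C3 and C2 are the α-carbon and carboxyl carbon of a ring B arylacetic acid, so an enolate–methide [4+2] union forms C3–C4 and O1–C2 and sets C3 in one event.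

## Retrosynthesis

**18 from 17 (O–Si bonds).** The two phenols are unmasked last, from the bis-silyl ether 17. Silyl ethers are chosen over acetals or benzyl ethers because only fluoride leaves the prenyl group, the chromene and the ortho-prenyl phenol untouched. The forward step asks only for buffered fluoride.

**17 from 16 (O1–C2).** Ring C is opened at the alkyl C–O bond, giving the phenol alcohol 16. The neighbouring cut, O1–C8a, would need a halogen on ring A and a metal-catalysed aryl etherification in the presence of three alkenes. The O1–C2 cut needs only an alcohol and a phenol. The forward reaction is an intramolecular Mitsunobu etherification at a primary carbon, so C3 is not touched. It requires that O2' stays silylated, so that only the ring A phenol can attack.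

**16 from 15 (change of oxidation level at C2).** No skeletal bond is cut. C2 is raised to the carboxyl level and rejoined to O1, giving the 3-aryl dihydrocoumarin 15. This costs one reduction later, but it places a carbonyl next to C3 and so makes C3 an enolate carbon. The forward step must reduce the aryl ester faster than the α-aryl centre can enolise.

**15 from 9 and 12 (C3–C4 and O1–C2, the key disconnection).** Cutting these two bonds splits the molecule into the ring B arylacetic acid 9 and the ring A sulfone 12. The sulfone releases the o-quinone methide 14, and the acid is activated as the mixed anhydride 13. The alternative cut at C3–C1' would require asymmetric α-arylation of a lactone with a hindered, pentasubstituted aryl halide and would create the same labile centre under stronger base. The chosen cut gives two halves of similar size, both from one cheap aldehyde, and lets a chiral isothiourea set C3 while ring C closes. The forward reaction must deliver facial selectivity at the enolate carbon, C-alkylation in preference to O-acylation of the phenol of 12, and a product that keeps its configuration.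

**9 from 6 (C2–C3).** The carboxyl carbon is removed by a one-carbon homologation in reverse: acid 9 from aldehyde 8, 8 from enol ether 7, and 7 from the aryl aldehyde 6. A benzylic halide/cyanide sequence is avoided because an ortho-silyloxybenzyl halide is itself a quinone methide precursor. The forward steps are a Wittig reaction, a mild enol ether hydrolysis and a Pinnick oxidation, all of which must spare the prenyl group, the chromene and the aryl silyl ether.

**6 from 3 and 4 (pyran ring: O4'–CMe2 and C5'–CH).** Silyl ether 6 comes from phenol 5. The chromene ring of 5 is cut back to the prenylated resorcinol aldehyde 3 and 3-methylbut-2-enal 4. Doing the prenylation first is what makes the annulation regiochemically unambiguous: with C3 of the aldehyde blocked and the 2-OH flanked on both sides, only O4/C5 can react.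

**3 from 1 and 2 (aryl–prenyl bond).** The prenyl group is disconnected from the carbon between the two oxygens, giving 2,4-dihydroxybenzaldehyde 1 and prenyl bromide 2. The formyl group is kept at this stage because it acidifies the 4-OH and ties up the 2-OH. The forward step is a direct phenoxide C-alkylation. It is short but unselective, and it is the accepted weak point of the ring B branch.

**12 from 1 (C–S bond, then reduction and silylation).** Sulfone 12 is cut at the benzylic C–S bond to the salicyl alcohol 11 and sulfinate. 11 comes from aldehyde 10 by reduction, and 10 from 1 by selective silylation of the unchelated 4-OH. The sulfone is preferred to a benzylic halide because it is stable on the bench and releases 14 only under base.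

## Roads not taken

**Alternative 1: Danheiser benzannulation of ring B.** Ring B would be cut across C1'–C2', C2'–C3' and C4'–C5'. This leads to the diazo enone A1, which already holds rings A and C with C3 configured, and the siloxyalkyne A2, which carries the prenyl group. In the forward direction, irradiation of A1 starts a cascade of Wolff rearrangement, [2+2] cycloaddition with A2, four-electron ring opening and six-electron ring closure, giving the resorcinol derivative A3.
- Merit: the regiochemistry of ring B is solved by construction. The prenyl group lands between the two oxygens, and the oxygens emerge differentiated as a free 2'-OH and a 4'-silyl ether. This is clearly better than step 1 of the chosen route.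
- Weak points: the key step does not create C3. The stereocentre must be installed earlier by a separate asymmetric operation, and in A1 it is allylic and γ to a carbonyl, so it is exposed to deconjugative isomerisation. A3 still lacks the pyran ring, so desilylation at O4', annulation with 4 and pivalate removal follow. The route is linear, because one partner carries almost the whole molecule.
- Comparison: the chosen plan concedes ring B regiocontrol. It sets against this two halves of equal weight from the same aldehyde and a key step that forms the stereocentre catalytically.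

**Alternative 2: double palladium-catalysed C–O coupling.** Both aryl–oxygen bonds, O1–C8a and O–C4', would be cut, leading to the dibromo diol A4. With Pd(OAc)2, a bulky di-tert-butylbiarylphosphine and Cs2CO3, the primary alcohol would couple with the ring A bromide and the tertiary (Z)-allylic alcohol with the ring B bromide. This would close ring C and the pyran in one operation to give A5, which differs from 17 only in its silyl groups.
- Merits: two rings close at once, and C3 in A4 has no adjacent carbonyl, so its configuration is never at risk. In this respect the alternative is safer than the chosen plan, which passes through the enolisable lactone 15.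
- Weak points: aryl etherification with a hindered tertiary alcohol is the least reliable case of this coupling, and a (Z)-allylic tertiary alcohol can ionise or dehydrate. The arylpalladium centre at C4' sits next to the prenyl alkene and can cyclise onto it. The primary alkoxide can undergo β-hydride elimination. A4 itself is a long linear target, and C3 would still have to be set by an auxiliary.
- Comparison: the chosen plan answers the configurational risk by reducing 15 at once. It sets against the alternative a much shorter, convergent access and no transition-metal step beside three alkenes.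

**Alternative 3: pterocarpan detour by chromene oxyarylation.** C3–C1' would be cut together with a temporary C4–O2' bond, leading to the 7-silyloxy-2H-chromene A6 and the ring B o-iodophenol A7. Under Pd(OAc)2, Ag2CO3 and a chiral ligand, A7 would add across C3=C4 of A6 to give the cis-fused pterocarpan A8. Reductive opening of the benzylic C4–O2' bond and desilylation would then lead to 18.
- Merits: it is the shortest route on paper. The aryl–C3 bond is made directly, neither partner needs homologation, and the two new centres are cis by mechanism, with only C3 surviving.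
- Weak points: enantiocontrol in this oxyarylation is far less developed than in enolate catalysis, and it consumes stoichiometric silver. A7 carries its own chromene alkene, of the same kind as the acceptor in A6, so self-reaction competes. The decisive problem is the ring opening. Hydrogenolysis of the benzylic ether would saturate the prenyl and chromene alkenes, and an acidic ionic reduction would free the 2'-OH next to the prenyl group under the very conditions that cyclise it.
- Comparison: the chosen plan is longer by the homologation, the lactone reduction and the Mitsunobu closure. It sets against this an asymmetric step of an established type and an endgame with no reductive step hostile to the alkenes.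

Key step: step 10

Remark on the chemistry (assumption): the sense of induction of the isothiourea is taken from the accepted model (enolate attacked anti to the catalyst's C2 phenyl group), which points to the (2S,3R) catalyst for 3R. The (2R,3S) antipode is used instead if the first run shows the opposite sense.

## Route

Step 1
Reactants: 1 2,4-dihydroxybenzaldehyde; 2 1-bromo-3-methylbut-2-ene (prenyl bromide)
Product: 3 2,4-dihydroxy-3-(3-methylbut-2-enyl)benzaldehyde
Conditions: KOH, H2O, 0 °C to rt
Reagents that add atoms: none
Why: Direct C-alkylation of a 4-acylresorcinol phenoxide in water, where hydrogen bonding to the oxygens favours C- over O-allylation and the carbon between the two oxygens is the most nucleophilic; this is the standard, if unselective, entry to 3-prenyl-2,4-dihydroxyaryl carbonyl compounds, and 3 is separated from its isomers by chromatography.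

Step 2
Reactants: 3 2,4-dihydroxy-3-(3-methylbut-2-enyl)benzaldehyde; 4 3-methylbut-2-enal
Product: 5 7-hydroxy-2,2-dimethyl-8-(3-methylbut-2-enyl)-2H-chromene-6-carbaldehyde
Conditions: ethylenediammonium diacetate (10 mol %), xylene, 140 °C
Reagents that add atoms: none
Why: Amine-salt-mediated Knoevenagel-type condensation of the phenol with the enal followed by oxa-6π electrocyclisation of the dienone is the standard 2,2-dimethylchromene annulation of resorcinols; with the carbon between the oxygens blocked by prenyl and the 2-OH flanked on both sides, only O4/C5 can react, which gives the linear chromene.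

Step 3
Reactants: 5 7-hydroxy-2,2-dimethyl-8-(3-methylbut-2-enyl)-2H-chromene-6-carbaldehyde
Product: 6 7-(tert-butyldimethylsilyloxy)-2,2-dimethyl-8-(3-methylbut-2-enyl)-2H-chromene-6-carbaldehyde
Conditions: TBSCl, imidazole, DMAP (cat.), DMF, rt to 40 °C
Reagents that add atoms: tert-butyldimethylsilyl chloride, CC(C)(C)[Si](C)(C)Cl
Why: Standard phenol silylation; DMAP and gentle warming overcome the hydrogen bond to the aldehyde and the flanking prenyl group, and the silyl ether later keeps this oxygen from closing a benzofuran or a dimethylchroman.

Step 4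
Reactants: 6 7-(tert-butyldimethylsilyloxy)-2,2-dimethyl-8-(3-methylbut-2-enyl)-2H-chromene-6-carbaldehyde
Product: 7 tert-butyl{[6-(2-methoxyethenyl)-2,2-dimethyl-8-(3-methylbut-2-enyl)-2H-chromen-7-yl]oxy}dimethylsilane (E/Z mixture)
Conditions: Ph3P(CH2OMe)Cl, KN(SiMe3)2, THF, 0 °C to rt
Reagents that add atoms: (methoxymethyl)triphenylphosphonium chloride, COC[P+](c1ccccc1)(c1ccccc1)c1ccccc1.[Cl-]
Why: Wittig methoxymethylenation with the non-stabilised ylide; the amide base leaves no nucleophilic alkoxide to attack the aryl silyl ether, and the alkene geometry is irrelevant because both isomers hydrolyse to the same aldehyde.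

Step 5
Reactants: 7 tert-butyl{[6-(2-methoxyethenyl)-2,2-dimethyl-8-(3-methylbut-2-enyl)-2H-chromen-7-yl]oxy}dimethylsilane (E/Z mixture)
Product: 8 2-[7-(tert-butyldimethylsilyloxy)-2,2-dimethyl-8-(3-methylbut-2-enyl)-2H-chromen-6-yl]acetaldehyde
Conditions: 88% aq HCO2H, CH2Cl2, 0 °C to rt
Reagents that add atoms: water, O
Why: Acid-catalysed enol ether hydrolysis (C-protonation, hydration of the oxocarbenium ion, loss of methanol); aryl silyl ethers tolerate aqueous formic acid, the prenyl group cannot cyclise while O7 is silylated, and the sensitive arylacetaldehyde is taken on crude.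

Step 6
Reactants: 8 2-[7-(tert-butyldimethylsilyloxy)-2,2-dimethyl-8-(3-methylbut-2-enyl)-2H-chromen-6-yl]acetaldehyde
Product: 9 2-[7-(tert-butyldimethylsilyloxy)-2,2-dimethyl-8-(3-methylbut-2-enyl)-2H-chromen-6-yl]acetic acid
Conditions: NaClO2, NaH2PO4, 2-methylbut-2-ene (excess), t-BuOH/H2O, 0 °C to rt
Reagents that add atoms: sodium chlorite, [Na+].[O-]Cl=O
Why: Pinnick oxidation; chlorite oxidises only the aldehyde, and the excess 2-methylbut-2-ene removes hypochlorous acid before it can attack the prenyl group, the chromene alkene or the electron-rich ring.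

Step 7
Reactants: 1 2,4-dihydroxybenzaldehyde
Product: 10 4-(tert-butyldimethylsilyloxy)-2-hydroxybenzaldehyde
Conditions: TBSCl (1.05 equiv), imidazole, CH2Cl2, 0 °C
Reagents that add atoms: tert-butyldimethylsilyl chloride, CC(C)(C)[Si](C)(C)Cl
Why: The 4-OH is the more acidic and is not held in the hydrogen bond to the aldehyde, so one equivalent of silyl chloride silylates it selectively.

Step 8
Reactants: 10 4-(tert-butyldimethylsilyloxy)-2-hydroxybenzaldehyde
Product: 11 5-(tert-butyldimethylsilyloxy)-2-(hydroxymethyl)phenol
Conditions: NaBH4, THF/EtOH, 0 °C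
Reagents that add atoms: none
Why: Borohydride reduction of the aldehyde to the salicyl alcohol; the short, cold, weakly basic reaction leaves the aryl silyl ether in place.

Step 9
Reactants: 11 5-(tert-butyldimethylsilyloxy)-2-(hydroxymethyl)phenol
Product: 12 5-(tert-butyldimethylsilyloxy)-2-[(4-methylbenzenesulfonyl)methyl]phenol
Conditions: p-TolSO2Na (excess), HCO2H, H2O/THF, rt
Reagents that add atoms: sodium p-toluenesulfinate, Cc1ccc(cc1)S(=O)[O-].[Na+]
Why: Acid-promoted substitution of an o-hydroxybenzyl alcohol by sulfinate through the benzylic cation/o-quinone methide; the soft sulfur nucleophile in excess outruns Friedel–Crafts self-condensation, and the sulfone is a bench-stable store of the methide.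

Step 10
Reactants: 9 2-[7-(tert-butyldimethylsilyloxy)-2,2-dimethyl-8-(3-methylbut-2-enyl)-2H-chromen-6-yl]acetic acid; 12 5-(tert-butyldimethylsilyloxy)-2-[(4-methylbenzenesulfonyl)methyl]phenol
Product: 15 (3R)-7-(tert-butyldimethylsilyloxy)-3-[7-(tert-butyldimethylsilyloxy)-2,2-dimethyl-8-(3-methylbut-2-enyl)-2H-chromen-6-yl]chroman-2-one, via pivalic mixed anhydride 13 (not isolated), via o-quinone methide 14 (not isolated)
Conditions: t-BuCOCl, i-Pr2NEt, CH2Cl2, 0 °C; then (2S,3R)-HyperBTM [(2S,3R)-3-isopropyl-2-phenyl-3,4-dihydro-2H-pyrimido[2,1-b]benzothiazole] (10 mol %), Cs2CO3, slow addition of 12, 0 °C to rt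
Reagents that add atoms: none
Why: The mixed anhydride 13 acylates the isothiourea and the acyl ammonium ion is deprotonated to the (Z)-configured C1-ammonium enolate, held coplanar with the catalyst by the 1,5 O···S contact, while Cs2CO3 deprotonates the phenol of 12 and expels p-toluenesulfinate to release the o-quinone methide 14 at low concentration. Michael addition of the enolate carbon to the exocyclic CH2 of 14 forms C3–C4 and rearomatises ring A, and the phenoxide so formed attacks the acyl ammonium carbonyl, forming O1–C2 and releasing the catalyst. Ring C therefore closes by 6-exo-trig lactonisation. The closest known reaction type is the formal [4+2] annulation of in situ generated o-quinone methides with chiral ammonium or azolium enolates of arylacetic acid derivatives, which gives 3-aryl-3,4-dihydrocoumarins. C3 is the only new stereocentre and is controlled by the catalyst alone: its C2 phenyl group shields one enolate face and the methide adds anti to it, which on the accepted model leads to 3R with the (2S,3R) catalyst. The step needs C–C bond formation to win over O-acylation of the phenol of 12 and over self-condensation of 14, and it needs the product to keep its configuration. The first is served by preforming 13 and adding 12 slowly, the second by the 7-silyloxy group, which is conjugated with the methide carbon and tempers 14, and the third by the heterogeneous weak base, the low temperature and immediate use of 15 in step 11.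

Step 11
Reactants: 15 (3R)-7-(tert-butyldimethylsilyloxy)-3-[7-(tert-butyldimethylsilyloxy)-2,2-dimethyl-8-(3-methylbut-2-enyl)-2H-chromen-6-yl]chroman-2-one
Product: 16 5-(tert-butyldimethylsilyloxy)-2-{(2R)-2-[7-(tert-butyldimethylsilyloxy)-2,2-dimethyl-8-(3-methylbut-2-enyl)-2H-chromen-6-yl]-3-hydroxypropyl}phenol
Conditions: LiBH4, THF, 0 °C (inverse addition)
Reagents that add atoms: none
Why: Aryl esters are among the most easily reduced esters, so LiBH4 opens the lactone to the phenol and the primary alcohol in the cold; adding 15 to excess hydride makes reduction faster than enolisation, and once C2 is a CH2OH group C3 can no longer epimerise.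

Step 12
Reactants: 16 5-(tert-butyldimethylsilyloxy)-2-{(2R)-2-[7-(tert-butyldimethylsilyloxy)-2,2-dimethyl-8-(3-methylbut-2-enyl)-2H-chromen-6-yl]-3-hydroxypropyl}phenol
Product: 17 (3R)-7-(tert-butyldimethylsilyloxy)-3-[7-(tert-butyldimethylsilyloxy)-2,2-dimethyl-8-(3-methylbut-2-enyl)-2H-chromen-6-yl]chroman
Conditions: PPh3, DIAD, THF, 0 °C to rt
Reagents that add atoms: none
Why: Intramolecular Mitsunobu etherification (6-exo-tet SN2 at the primary C2), the standard closure of isoflavans from 2-aryl-3-(2-hydroxyaryl)propan-1-ols; C3 is not a reacting centre, and with O2' silylated only the ring A phenol can act as the nucleophile.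

Step 13
Reactants: 17 (3R)-7-(tert-butyldimethylsilyloxy)-3-[7-(tert-butyldimethylsilyloxy)-2,2-dimethyl-8-(3-methylbut-2-enyl)-2H-chromen-6-yl]chroman
Product: 18 (3R)-3-[7-hydroxy-2,2-dimethyl-8-(3-methylbut-2-enyl)-2H-chromen-6-yl]chroman-7-ol
Conditions: TBAF, AcOH, THF, 0 °C
Reagents that add atoms: none
Why: Fluoride cleaves both aryl silyl ethers in the cold; acetic acid buffers the phenoxides against air oxidation, and the medium is never acidic enough to cyclise the prenyl group onto the freed 2'-OH.

## Compound list

1 | 2,4-dihydroxybenzaldehyde | O=Cc1ccc(O)cc1O | starting material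
2 | 1-bromo-3-methylbut-2-ene (prenyl bromide) | CC(C)=CCBr | starting material
3 | 2,4-dihydroxy-3-(3-methylbut-2-enyl)benzaldehyde | CC(C)=CCc1c(O)ccc(C=O)c1O | intermediate
4 | 3-methylbut-2-enal | CC(C)=CC=O | starting material
5 | 7-hydroxy-2,2-dimethyl-8-(3-methylbut-2-enyl)-2H-chromene-6-carbaldehyde | CC(C)=CCc1c(O)c(C=O)cc2c1OC(C)(C)C=C2 | intermediate
6 | 7-(tert-butyldimethylsilyloxy)-2,2-dimethyl-8-(3-methylbut-2-enyl)-2H-chromene-6-carbaldehyde | CC(C)=CCc1c(O[Si](C)(C)C(C)(C)C)c(C=O)cc2c1OC(C)(C)C=C2 | intermediate
7 | tert-butyl{[6-(2-methoxyethenyl)-2,2-dimethyl-8-(3-methylbut-2-enyl)-2H-chromen-7-yl]oxy}dimethylsilane, E/Z mixture | CC(C)=CCc1c(O[Si](C)(C)C(C)(C)C)c(C=COC)cc2c1OC(C)(C)C=C2 | intermediate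
8 | 2-[7-(tert-butyldimethylsilyloxy)-2,2-dimethyl-8-(3-methylbut-2-enyl)-2H-chromen-6-yl]acetaldehyde | CC(C)=CCc1c(O[Si](C)(C)C(C)(C)C)c(CC=O)cc2c1OC(C)(C)C=C2 | intermediate
9 | 2-[7-(tert-butyldimethylsilyloxy)-2,2-dimethyl-8-(3-methylbut-2-enyl)-2H-chromen-6-yl]acetic acid | CC(C)=CCc1c(O[Si](C)(C)C(C)(C)C)c(CC(=O)O)cc2c1OC(C)(C)C=C2 | intermediate
10 | 4-(tert-butyldimethylsilyloxy)-2-hydroxybenzaldehyde | O=Cc1ccc(O[Si](C)(C)C(C)(C)C)cc1O | intermediate
11 | 5-(tert-butyldimethylsilyloxy)-2-(hydroxymethyl)phenol | OCc1ccc(O[Si](C)(C)C(C)(C)C)cc1O | intermediate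
12 | 5-(tert-butyldimethylsilyloxy)-2-[(4-methylbenzenesulfonyl)methyl]phenol | Cc1ccc(cc1)S(=O)(=O)Cc1ccc(O[Si](C)(C)C(C)(C)C)cc1O | intermediate
13 | mixed anhydride of 9 with pivalic acid (not isolated) | CC(C)=CCc1c(O[Si](C)(C)C(C)(C)C)c(CC(=O)OC(=O)C(C)(C)C)cc2c1OC(C)(C)C=C2 | intermediate
14 | 3-(tert-butyldimethylsilyloxy)-6-methylidenecyclohexa-2,4-dien-1-one (o-quinone methide, not isolated) | C=C1C=CC(O[Si](C)(C)C(C)(C)C)=CC1=O | intermediate
15 | (3R)-7-(tert-butyldimethylsilyloxy)-3-[7-(tert-butyldimethylsilyloxy)-2,2-dimethyl-8-(3-methylbut-2-enyl)-2H-chromen-6-yl]chroman-2-one | CC(C)=CCc1c(O[Si](C)(C)C(C)(C)C)c([C@@H]2C(=O)Oc3cc(O[Si](C)(C)C(C)(C)C)ccc3C2)cc2c1OC(C)(C)C=C2 | intermediate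
16 | 5-(tert-butyldimethylsilyloxy)-2-{(2R)-2-[7-(tert-butyldimethylsilyloxy)-2,2-dimethyl-8-(3-methylbut-2-enyl)-2H-chromen-6-yl]-3-hydroxypropyl}phenol | CC(C)=CCc1c(O[Si](C)(C)C(C)(C)C)c([C@H](CO)Cc3ccc(O[Si](C)(C)C(C)(C)C)cc3O)cc2c1OC(C)(C)C=C2 | intermediate
17 | (3R)-7-(tert-butyldimethylsilyloxy)-3-[7-(tert-butyldimethylsilyloxy)-2,2-dimethyl-8-(3-methylbut-2-enyl)-2H-chromen-6-yl]chroman | CC(C)=CCc1c(O[Si](C)(C)C(C)(C)C)c([C@@H]2COc3cc(O[Si](C)(C)C(C)(C)C)ccc3C2)cc2c1OC(C)(C)C=C2 | intermediate
18 | (3R)-3-[7-hydroxy-2,2-dimethyl-8-(3-methylbut-2-enyl)-2H-chromen-6-yl]chroman-7-ol | CC(C)=CCc1c(O)c([C@@H]2COc3cc(O)ccc3C2)cc2c1OC(C)(C)C=C2 | target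

## Step count and risk

Total step count: 13. Longest linear sequence: 10 steps (steps 1 to 6, then 10 to 13). The ring A branch (steps 7 to 9) is three steps.

**Step 10 (key step).** Three processes are most likely to go wrong.
- O-acylation of the phenol of 12 by the acyl ammonium ion may compete with release of the methide and C–C bond formation.
- The unsubstituted methide may oligomerise.
- Enantioselectivity may be eroded, either because the ortho-silyloxy group twists the enolate aryl ring or because the product epimerises under carbonate.

The fallback replaces catalyst control by an Evans auxiliary alkylation. It sets out from 9 and 11 and returns at 16. Acid 9 is converted through its pivalic mixed anhydride and lithiated (R)-4-benzyloxazolidin-2-one into (R)-4-benzyl-3-{2-[7-(tert-butyldimethylsilyloxy)-2,2-dimethyl-8-(3-methylbut-2-enyl)-2H-chromen-6-yl]acetyl}oxazolidin-2-one F1. Separately, 11 is allylated selectively at the phenol (allyl bromide, K2CO3, acetone) to [2-(allyloxy)-4-(tert-butyldimethylsilyloxy)phenyl]methanol F2. F2 is converted with CBr4 and PPh3 into 2-(allyloxy)-1-(bromomethyl)-4-(tert-butyldimethylsilyloxy)benzene F3, which is used at once. The sodium enolate of F1 (NaN(SiMe3)2, THF, −78 °C) is alkylated by F3 anti to the benzyl group of the auxiliary, giving the (2R)-configured alkylated imide F4. LiBH4 removes the auxiliary reductively to give (2R)-3-[2-(allyloxy)-4-(tert-butyldimethylsilyloxy)phenyl]-2-[7-(tert-butyldimethylsilyloxy)-2,2-dimethyl-8-(3-methylbut-2-enyl)-2H-chromen-6-yl]propan-1-ol F5. Deallylation with Pd(PPh3)4 and morpholine then gives 16.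

**Step 1.** Phenoxide allylation is likely to be poorly selective, with O-alkylation, attack at C5 and double alkylation lowering the yield of 3. The fallback installs the prenyl group by a Claisen rearrangement. It sets out from 1 and returns at 3. The 4-OH of 1 is etherified with 3-chloro-3-methylbut-1-yne (DBU, catalytic CuCl2, MeCN) to 2-hydroxy-4-[(2-methylbut-3-yn-2-yl)oxy]benzaldehyde F6. F6 is semi-hydrogenated over Pd/CaCO3 poisoned with Pb(OAc)2 and quinoline to 2-hydroxy-4-[(2-methylbut-3-en-2-yl)oxy]benzaldehyde F7. Heating F7 in N,N-diethylaniline moves the allyl unit, with inversion, to the carbon between the two oxygens and gives 3.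

**Step 2.** Condensation at C5 may be sluggish, because the 4-OH is deactivated by the para formyl group, and the enal may then be lost to self-condensation. The fallback builds the pyran by an aryl propargyl ether rearrangement. It sets out from 3 and returns at 5. The 4-OH of 3 is etherified with 3-chloro-3-methylbut-1-yne (DBU, catalytic CuCl2, MeCN) to 2-hydroxy-3-(3-methylbut-2-enyl)-4-[(2-methylbut-3-yn-2-yl)oxy]benzaldehyde F8. Heating F8 in N,N-diethylaniline brings about propargyl Claisen rearrangement to the only free ortho carbon, a 1,5-hydrogen shift and oxa-6π closure to 5.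

**Step 5.** The acid may attack the prenyl group (hydration, or cyclisation with loss of the silyl group), and the arylacetaldehyde may self-condense. The fallback avoids acid altogether. It sets out from 6 and returns at 8. Methylenation of 6 (Ph3PCH3Br, KN(SiMe3)2) gives tert-butyl{[6-ethenyl-2,2-dimethyl-8-(3-methylbut-2-enyl)-2H-chromen-7-yl]oxy}dimethylsilane F9. 9-BBN hydroborates only the terminal alkene of F9, and oxidation with NaBO3·4H2O gives 2-[7-(tert-butyldimethylsilyloxy)-2,2-dimethyl-8-(3-methylbut-2-enyl)-2H-chromen-6-yl]ethanol F10. Dess–Martin periodinane buffered with NaHCO3 oxidises F10 to 8.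

**Step 11.** The α-aryl lactone may enolise and lose configuration before hydride is delivered, and the 2'-silyl group may migrate to the new alkoxide. The fallback takes the stereocentre out of the lactone before any reduction. It sets out from 15, still in the annulation mixture, and returns at 16. After filtration from the carbonate, methanol and DMAP open 15 to methyl (2R)-2-[7-(tert-butyldimethylsilyloxy)-2,2-dimethyl-8-(3-methylbut-2-enyl)-2H-chromen-6-yl]-3-[4-(tert-butyldimethylsilyloxy)-2-hydroxyphenyl]propanoate F11. This open-chain ester is far less acidic at C3 than the lactone. It is reduced with i-Bu2AlH in CH2Cl2 at −78 °C, a non-basic hydride, to 16.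

## Further compounds

F1 | step 10 | (R)-4-benzyl-3-{2-[7-(tert-butyldimethylsilyloxy)-2,2-dimethyl-8-(3-methylbut-2-enyl)-2H-chromen-6-yl]acetyl}oxazolidin-2-one | CC(C)=CCc1c(O[Si](C)(C)C(C)(C)C)c(CC(=O)N3[C@H](Cc4ccccc4)COC3=O)cc2c1OC(C)(C)C=C2
F2 | step 10 | [2-(allyloxy)-4-(tert-butyldimethylsilyloxy)phenyl]methanol | C=CCOc1cc(O[Si](C)(C)C(C)(C)C)ccc1CO
F3 | step 10 | 2-(allyloxy)-1-(bromomethyl)-4-(tert-butyldimethylsilyloxy)benzene | C=CCOc1cc(O[Si](C)(C)C(C)(C)C)ccc1CBr
F4 | step 10 | (R)-4-benzyl-3-{(2R)-3-[2-(allyloxy)-4-(tert-butyldimethylsilyloxy)phenyl]-2-[7-(tert-butyldimethylsilyloxy)-2,2-dimethyl-8-(3-methylbut-2-enyl)-2H-chromen-6-yl]propanoyl}oxazolidin-2-one | CC(C)=CCc1c(O[Si](C)(C)C(C)(C)C)c([C@H](C(=O)N3[C@H](Cc4ccccc4)COC3=O)Cc5ccc(O[Si](C)(C)C(C)(C)C)cc5OCC=C)cc2c1OC(C)(C)C=C2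
F5 | step 10 | (2R)-3-[2-(allyloxy)-4-(tert-butyldimethylsilyloxy)phenyl]-2-[7-(tert-butyldimethylsilyloxy)-2,2-dimethyl-8-(3-methylbut-2-enyl)-2H-chromen-6-yl]propan-1-ol | CC(C)=CCc1c(O[Si](C)(C)C(C)(C)C)c([C@H](CO)Cc3ccc(O[Si](C)(C)C(C)(C)C)cc3OCC=C)cc2c1OC(C)(C)C=C2
F6 | step 1 | 2-hydroxy-4-[(2-methylbut-3-yn-2-yl)oxy]benzaldehyde | C#CC(C)(C)Oc1ccc(C=O)c(O)c1
F7 | step 1 | 2-hydroxy-4-[(2-methylbut-3-en-2-yl)oxy]benzaldehyde | C=CC(C)(C)Oc1ccc(C=O)c(O)c1
F8 | step 2 | 2-hydroxy-3-(3-methylbut-2-enyl)-4-[(2-methylbut-3-yn-2-yl)oxy]benzaldehyde | C#CC(C)(C)Oc1ccc(C=O)c(O)c1CC=C(C)C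
F9 | step 5 | tert-butyl{[6-ethenyl-2,2-dimethyl-8-(3-methylbut-2-enyl)-2H-chromen-7-yl]oxy}dimethylsilane | CC(C)=CCc1c(O[Si](C)(C)C(C)(C)C)c(C=C)cc2c1OC(C)(C)C=C2
F10 | step 5 | 2-[7-(tert-butyldimethylsilyloxy)-2,2-dimethyl-8-(3-methylbut-2-enyl)-2H-chromen-6-yl]ethanol | CC(C)=CCc1c(O[Si](C)(C)C(C)(C)C)c(CCO)cc2c1OC(C)(C)C=C2
F11 | step 11 | methyl (2R)-2-[7-(tert-butyldimethylsilyloxy)-2,2-dimethyl-8-(3-methylbut-2-enyl)-2H-chromen-6-yl]-3-[4-(tert-butyldimethylsilyloxy)-2-hydroxyphenyl]propanoate | CC(C)=CCc1c(O[Si](C)(C)C(C)(C)C)c([C@H](C(=O)OC)Cc3ccc(O[Si](C)(C)C(C)(C)C)cc3O)cc2c1OC(C)(C)C=C2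
A1 | alternative 1 | (E)-1-diazo-4-[(3R)-7-(pivaloyloxy)chroman-3-yl]but-3-en-2-one | [N-]=[N+]=CC(=O)/C=C/[C@@H]1COc2cc(OC(=O)C(C)(C)C)ccc2C1
A2 | alternative 1 | triisopropyl[(5-methylhex-4-en-1-yn-1-yl)oxy]silane | CC(C)=CCC#CO[Si](C(C)C)(C(C)C)C(C)C
A3 | alternative 1 | (R)-3-[2-hydroxy-3-(3-methylbut-2-enyl)-4-(triisopropylsilyloxy)phenyl]chroman-7-yl pivalate | CC(C)=CCc1c(O)c([C@@H]2COc3cc(OC(=O)C(C)(C)C)ccc3C2)ccc1O[Si](C(C)C)(C(C)C)C(C)C
A4 | alternative 2 | (3Z)-4-{2-bromo-5-[(2R)-1-[2-bromo-4-(triisopropylsilyloxy)phenyl]-3-hydroxypropan-2-yl]-3-(3-methylbut-2-enyl)-4-(triisopropylsilyloxy)phenyl}-2-methylbut-3-en-2-ol | CC(C)=CCc1c(O[Si](C(C)C)(C(C)C)C(C)C)c([C@H](CO)Cc2ccc(O[Si](C(C)C)(C(C)C)C(C)C)cc2Br)cc(/C=C\C(C)(C)O)c1Br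
A5 | alternative 2 | (3R)-7-(triisopropylsilyloxy)-3-[2,2-dimethyl-8-(3-methylbut-2-enyl)-7-(triisopropylsilyloxy)-2H-chromen-6-yl]chroman | CC(C)=CCc1c(O[Si](C(C)C)(C(C)C)C(C)C)c([C@@H]2COc3cc(O[Si](C(C)C)(C(C)C)C(C)C)ccc3C2)cc2c1OC(C)(C)C=C2
A6 | alternative 3 | 7-(tert-butyldimethylsilyloxy)-2H-chromene | C1=Cc2ccc(O[Si](C)(C)C(C)(C)C)cc2OC1
A7 | alternative 3 | 6-iodo-2,2-dimethyl-8-(3-methylbut-2-enyl)-2H-chromen-7-ol | CC(C)=CCc1c(O)c(I)cc2c1OC(C)(C)C=C2
A8 | alternative 3 | cis-(6aR,11aR)-pterocarpan carrying the complete ring B and the C7 tert-butyldimethylsilyl ether (isoflavan numbering) | CC(C)=CCc1c2O[C@H]3c4ccc(O[Si](C)(C)C(C)(C)C)cc4OC[C@H]3c2cc2c1OC(C)(C)C=C2
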